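The noon run holds 2.24 times the reagent of the spring run, and at its last reading 2.25 times the target. With the substrate charge equal, target, crystals counted, rises with the reagent charge in these two runs.

| setting | spring | noon | flask |
|---|---|---|---|
| substrate | 2 M | 2 M | 2.0 M |
| reagent | 0.67 M | 1.5 M | 1.00 M |
| remark | run made earlier | run made earlier |  |
| time |  |  | 10 d |

| run | time / d | target / % | crystals / % | substrate / % |
|---|---|---|---|---|
| spring | 0.625 | 15.7 | 9.6 | 79.4 |
| spring | 2.08 | 21.8 | 17.2 | 69.0 |
| spring | 4.00 | 20.4 | 19.7 | 66.4 |
| spring | 6.00 | 21.0 | 18.2 | 65.0 |
| spring | 8.00 | 21.0 | 19.3 | 65.6 |
| noon | 1.67 | 41.7 | 38.2 | 39.2 |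
| noon | 3.00 | 47.8 | 44.6 | 31.1 |
| noon | 5.00 | 49.5 | 46.0 | 28.3 |
| noon | 6.00 | 49.2 | 48.5 | 28.5 |
| noon | 8.00 | 47.2 | 45.8 | 26.6 |

(standard deviation of a reading: 1 percentage point)

- amounts and yields of target count crystals too
- given per volume of solution although it is solid: crystals
- a reading of substrate is of its free form alone

- amount of target and crystals together at 10 d, in percent of the substrate charged
- concentration of target in solution at 10 d, in percent of saturation

From 4.00 d in the spring run and 5.00 d in the noon run, the readings stay level within their scatter. Plateau target then averages 20.8% and 48.6%. Substrate lost reads 0.687 M and 1.44 M, close to the reagent charged, so reagent is the limiting reagent in both runs.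

Target made per reagent charged reads 0.621 in the spring run and 0.648 in the noon run. Their mean puts the flask at 31.7%.

The weak link is the assumption of one constant value. The small difference between the runs is therefore carried as a correction, linear in reagent charge, which gives 0.632. This is the target share: target with crystals, per reagent charged, on the plateau. The flask then reaches 31.6%.

Target minus crystals reads 0.0347 M and 0.0373 M in the two runs. The 0.632 M of target reckoned for the flask stands far above that, so crystals should remain in the flask and its solution should stand near 100% of saturation.

The forecast gives 34% and 100% by another route, holding that “the flask should be saturated by 10 d”, and its 34% stands 2.4 percentage points above this reckoning.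

The flask gives 32.0% and 98.5%.

    substrate + reagent ⇌ target (K = 1.90 /M, k = 0.0276 /M/h)
    substrate + reagent ⇌ isomer of the product (K = 87.0 /M, k = 0.0119 /M/h)
    crystals ⇌ target, rate k3*(cs3 - [target]) while solid is left; crystals form when [target] > cs3 (solubility = 41.0 mM, k = 0.239 /h)

The flask's target share comes to 0.641, against 0.632 estimated. In the flask, the substrate that is neither free nor target, crystals counted, stands as isomer of the product, 17.2% at 10.0 d. A neighbour flask charged with 1.7 M of reagent, its substrate and time held, reckons at 53.7% with the same share. That neighbour holds 54.8% of target and crystals together at 10.0 d.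

The numbers in the tables are simulated for an exercise, noise included.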